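Numbering: chain C1 (ethyl CH3) to C12 (ketone), with carbinol C4, carboxyl-bearing C5, alkene C6=C7 and methyl-bearing C9; ring O1', C2' (lactone C=O), C3', C4' (enol carbon), C5', C6' (methyl-bearing). The enabling feature is that C12–C3'–C2'(=O)–O1' is an acylacetate whose alcohol part C6'–C5'–C4' is (R)-3-hydroxybutanoate, so the ring bond C3'–C4' is a Claisen bond between an active methylene and an ester carbon.
Retrosynthetic cuts, in order: C3'–C4' (Dieckmann); O1'–C2' and C12–C3' (acylketene from Meldrum's acid plus methyl (R)-3-hydroxybutanoate); C6=C7 (Julia–Kocienski olefination); C5–C6 (vinyl opening of an epoxide); C4=C5 (Wittig).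
Forward: the C1–C6 aldehyde from (S)-2-methylbutan-1-ol is joined to the C7–C12 sulfone from (R)-citronellol, the C5 and C12 carboxyl groups are unveiled one after the other, the acylacetate is attached, and the only ring of the target, the dihydropyranone, closes in the penultimate step.
Stereochemistry: C3 from (S)-2-methylbutan-1-ol; C4 and C5 from a Sharpless epoxidation and its invertive opening; C9 from (R)-citronellol; C6' from methyl (R)-3-hydroxybutanoate; the 6E alkene from the Julia–Kocienski reaction.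

Key step: step 18

Remark: the acylpyranone is written as the 4-hydroxy enol tautomer of the target SMILES, and epoxide 17 is carried as a mixture of epimers at C12 because that centre is erased in step 14.

Step 1
Reactants: 1 (S)-2-methylbutan-1-ol
Product: 3 ethyl (2E,4S)-4-methylhex-2-enoate, via (S)-2-methylbutanal 2 (not isolated)
Conditions: TEMPO (cat.), PhI(OAc)2, CH2Cl2, rt; then Ph3P=CHCO2Et, rt
Reagents that add atoms: ethyl (triphenyl-λ5-phosphanylidene)acetate, CCOC(=O)C=P(c1ccccc1)(c1ccccc1)c1ccccc1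
Why: The nitroxyl-catalysed oxidation stops at the aldehyde, which is trapped in the same flask by the stabilised ylide in an E-selective Wittig olefination before it can racemise at C3 or be lost by evaporation.

Step 2
Reactants: 3 ethyl (2E,4S)-4-methylhex-2-enoate
Product: 4 (2E,4S)-4-methylhex-2-en-1-ol
Conditions: i-Bu2AlH, CH2Cl2, −78 °C; aq. potassium sodium tartrate
Reagents that add atoms: none
Why: Ester reduction with i-Bu2AlH at low temperature is a clean 1,2-reduction of an enoate to the allylic alcohol and touches neither the alkene nor C3.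

Step 3
Reactants: 4 (2E,4S)-4-methylhex-2-en-1-ol
Product: 5 [(2R,3R)-3-[(2S)-butan-2-yl]oxiran-2-yl]methanol
Conditions: Ti(OiPr)4 (cat.), D-(−)-diethyl tartrate (cat.), t-BuOOH, 4 Å MS, CH2Cl2, −20 °C
Reagents that add atoms: tert-butyl hydroperoxide, CC(C)(C)OO
Why: Sharpless asymmetric epoxidation is reagent-controlled for E-allylic alcohols, and the D-(−)-tartrate catalyst delivers oxygen to the face that gives the (2R,3R)-epoxide, which fixes C4 and the configuration from which C5 is derived.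

Step 4
Reactants: 5 [(2R,3R)-3-[(2S)-butan-2-yl]oxiran-2-yl]methanol
Product: 6 (2S,3R,4S)-2-ethenyl-4-methylhexane-1,3-diol
Conditions: CH2=CHMgBr (excess), CuI (cat.), THF/Et2O, −40 → −10 °C; aq. NH4Cl
Reagents that add atoms: vinylmagnesium bromide, C=C[Mg]Br
Why: Copper-catalysed Grignard opening of a 2,3-epoxy alcohol is an SN2 attack at the carbon next to the carbinol (C5) because the α-branched sec-butyl group blocks C4, and the inversion at C5 sets the anti relation between the C4 hydroxyl and the new vinyl group that carries C6.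

Step 5
Reactants: 6 (2S,3R,4S)-2-ethenyl-4-methylhexane-1,3-diol
Product: 7 (2S,3R,4S)-1,3-bis[(tert-butyldimethylsilyl)oxy]-2-ethenyl-4-methylhexane
Conditions: TBSOTf, 2,6-lutidine, CH2Cl2, 0 °C
Reagents that add atoms: tert-butyldimethylsilyl trifluoromethanesulfonate, CC(C)(C)[Si](C)(C)OS(=O)(=O)C(F)(F)F
Why: Silyl ether formation with the silyl triflate and a hindered base protects the primary hydroxyl and the crowded secondary one in a single operation.

Step 6
Reactants: 7 (2S,3R,4S)-1,3-bis[(tert-butyldimethylsilyl)oxy]-2-ethenyl-4-methylhexane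
Product: 8 (2S,3R,4S)-3-[(tert-butyldimethylsilyl)oxy]-2-{[(tert-butyldimethylsilyl)oxy]methyl}-4-methylhexanal
Conditions: O3, CH2Cl2, −78 °C; then PPh3, −78 °C → rt
Reagents that add atoms: ozone, [O-][O+]=O
Why: Ozonolysis with reductive work-up cleaves the only alkene to the C6 aldehyde under neutral conditions that leave the α-stereocentre C5 and both silyl ethers untouched.

Step 7
Reactants: 9 (R)-citronellol
Product: 10 5-{[(3R)-3,7-dimethyloct-6-en-1-yl]sulfanyl}-1-phenyl-1H-tetrazole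
Conditions: 1-phenyl-1H-tetrazole-5-thiol, PPh3, DIAD, THF, 0 °C → rt
Reagents that add atoms: 1-phenyl-1H-tetrazole-5-thiol, Sc1nnnn1-c1ccccc1
Why: Mitsunobu thioetherification of an unhindered primary alcohol with the acidic tetrazolethiol is routine and affects neither the remote C9 stereocentre nor the trisubstituted alkene.

Step 8
Reactants: 10 5-{[(3R)-3,7-dimethyloct-6-en-1-yl]sulfanyl}-1-phenyl-1H-tetrazole
Product: 11 5-{[(3R)-3,7-dimethyloct-6-en-1-yl]sulfonyl}-1-phenyl-1H-tetrazole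
Conditions: (NH4)6Mo7O24·4H2O (cat.), 30% aq. H2O2, EtOH, 0 °C → rt
Reagents that add atoms: hydrogen peroxide, OO
Why: Molybdate-catalysed sulfide oxidation takes the aryl alkyl sulfide to the sulfone much faster than the peroxo species epoxidises an unactivated trisubstituted alkene.

Step 9
Reactants: 8 (2S,3R,4S)-3-[(tert-butyldimethylsilyl)oxy]-2-{[(tert-butyldimethylsilyl)oxy]methyl}-4-methylhexanal and 11 5-{[(3R)-3,7-dimethyloct-6-en-1-yl]sulfonyl}-1-phenyl-1H-tetrazole
Product: 12 (3S,4R,5S,6E,9R)-4-[(tert-butyldimethylsilyl)oxy]-5-{[(tert-butyldimethylsilyl)oxy]methyl}-3,9,13-trimethyltetradeca-6,12-diene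
Conditions: 11, KN(SiMe3)2, DME, −60 °C; then 8, −60 °C → rt
Reagents that add atoms: none
Why: In the Julia–Kocienski olefination the potassium salt of the phenyltetrazolyl sulfone adds to the aldehyde and the adduct collapses by Smiles rearrangement and loss of SO2, a sequence that is reliably E-selective for an unbranched sulfone and an α-branched aldehyde in DME, while the low temperature and fast addition protect C5 from enolisation.

Step 10
Reactants: 12 (3S,4R,5S,6E,9R)-4-[(tert-butyldimethylsilyl)oxy]-5-{[(tert-butyldimethylsilyl)oxy]methyl}-3,9,13-trimethyltetradeca-6,12-diene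
Product: 13 (2S,3E,6R)-2-[(1R,2S)-1-[(tert-butyldimethylsilyl)oxy]-2-methylbutyl]-6,10-dimethylundeca-3,9-dien-1-ol
Conditions: HF·pyridine, pyridine, THF, 0 °C
Reagents that add atoms: none
Why: Selective desilylation with buffered HF·pyridine removes the primary silyl ether far faster than the secondary one, which is flanked by two branched carbons.

Step 11
Reactants: 13 (2S,3E,6R)-2-[(1R,2S)-1-[(tert-butyldimethylsilyl)oxy]-2-methylbutyl]-6,10-dimethylundeca-3,9-dien-1-ol
Product: 15 (2R,3E,6R)-2-[(1R,2S)-1-[(tert-butyldimethylsilyl)oxy]-2-methylbutyl]-6,10-dimethylundeca-3,9-dienoic acid, via C5 aldehyde 14 (not isolated)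
Conditions: TEMPO (cat.), PhI(OAc)2, CH2Cl2, rt; then t-BuOH, 2-methyl-2-butene, aq. NaClO2/NaH2PO4, 0 °C → rt
Reagents that add atoms: sodium chlorite, [Na+].[O-]Cl=O
Why: Nitroxyl-catalysed oxidation followed in the same flask by Pinnick oxidation takes the alcohol to the acid without base, so the β,γ-unsaturated aldehyde 14 should neither epimerise at C5 nor move into conjugation, and 2-methyl-2-butene keeps hypochlorite away from both alkenes.

Step 12
Reactants: 15 (2R,3E,6R)-2-[(1R,2S)-1-[(tert-butyldimethylsilyl)oxy]-2-methylbutyl]-6,10-dimethylundeca-3,9-dienoic acid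
Product: 16 2-(trimethylsilyl)ethyl (2R,3E,6R)-2-[(1R,2S)-1-[(tert-butyldimethylsilyl)oxy]-2-methylbutyl]-6,10-dimethylundeca-3,9-dienoate
Conditions: Me3SiCH2CH2OH, PPh3, DIAD, THF, 0 °C → rt
Reagents that add atoms: 2-(trimethylsilyl)ethanol, C[Si](C)(C)CCO
Why: Mitsunobu esterification activates the alcohol and not the acid, so the α-branched β,γ-unsaturated acid reacts as its carboxylate and never passes through an acyl species that could enolise at C5.

Step 13
Reactants: 16 2-(trimethylsilyl)ethyl (2R,3E,6R)-2-[(1R,2S)-1-[(tert-butyldimethylsilyl)oxy]-2-methylbutyl]-6,10-dimethylundeca-3,9-dienoate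
Product: 17 2-(trimethylsilyl)ethyl (2R,3E,6R)-2-[(1R,2S)-1-[(tert-butyldimethylsilyl)oxy]-2-methylbutyl]-8-(3,3-dimethyloxiran-2-yl)-6-methyloct-3-enoate
Conditions: mCPBA (1 equiv), NaHCO3, CH2Cl2, −20 → 0 °C
Reagents that add atoms: 3-chloroperoxybenzoic acid, OOC(=O)c1cccc(Cl)c1
Why: Prilezhaev epoxidation with one equivalent of peracid selects the electron-rich trisubstituted alkene at C12 over the C6=C7 alkene, which is only disubstituted, deactivated by the neighbouring ester and shielded by the branched C5; the new oxirane centre forms without control and is removed in step 14.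

Step 14
Reactants: 17 2-(trimethylsilyl)ethyl (2R,3E,6R)-2-[(1R,2S)-1-[(tert-butyldimethylsilyl)oxy]-2-methylbutyl]-8-(3,3-dimethyloxiran-2-yl)-6-methyloct-3-enoate
Product: 18 2-(trimethylsilyl)ethyl (2R,3E,6R)-2-[(1R,2S)-1-[(tert-butyldimethylsilyl)oxy]-2-methylbutyl]-6-methyl-9-oxonon-3-enoate
Conditions: H5IO6, THF/H2O, 0 °C
Reagents that add atoms: none
Why: Periodic acid hydrolyses the trisubstituted epoxide and cleaves the resulting glycol in one operation (Malaprade cleavage) to give the C12 aldehyde and acetone, under conditions mild enough for the silyl ether and the silylethyl ester.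

Step 15
Reactants: 18 2-(trimethylsilyl)ethyl (2R,3E,6R)-2-[(1R,2S)-1-[(tert-butyldimethylsilyl)oxy]-2-methylbutyl]-6-methyl-9-oxonon-3-enoate
Product: 19 (4R,6E,8R)-8-[(1R,2S)-1-[(tert-butyldimethylsilyl)oxy]-2-methylbutyl]-4-methyl-9-oxo-9-[2-(trimethylsilyl)ethoxy]non-6-enoic acid
Conditions: NaClO2, NaH2PO4, 2-methyl-2-butene, t-BuOH/H2O, 0 °C → rt
Reagents that add atoms: sodium chlorite, [Na+].[O-]Cl=O
Why: Pinnick oxidation converts the unhindered aldehyde into the C12 acid without affecting the alkene, the silyl ether or the C5 ester.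

Step 16
Reactants: 19 (4R,6E,8R)-8-[(1R,2S)-1-[(tert-butyldimethylsilyl)oxy]-2-methylbutyl]-4-methyl-9-oxo-9-[2-(trimethylsilyl)ethoxy]non-6-enoic acid and 20 Meldrum's acid
Product: 21 acyl Meldrum's acid of 19 (enol form)
Conditions: DCC, DMAP, CH2Cl2, 0 °C → rt
Reagents that add atoms: none
Why: Carbodiimide/DMAP C-acylation of Meldrum's acid is the standard route from an unhindered alkanoic acid to a β-keto ester, and the C5 ester is inert to it.

Step 17
Reactants: 21 acyl Meldrum's acid of 19 (enol form) and 22 methyl (R)-3-hydroxybutanoate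
Product: 23 11-[(2R)-4-methoxy-4-oxobutan-2-yl] 1-[2-(trimethylsilyl)ethyl] (2R,3E,6R)-2-[(1R,2S)-1-[(tert-butyldimethylsilyl)oxy]-2-methylbutyl]-6-methyl-9-oxoundec-3-enedioate
Conditions: toluene, 80 °C
Reagents that add atoms: none
Why: Thermal cycloreversion of the acyl Meldrum's acid releases acetone and CO2 to give an acylketene that is captured by the secondary alcohol 22, which forms the O1'–C2' ester with retention at C6' because the carbinol C–O bond is never broken.

Step 18
Reactants: 23 11-[(2R)-4-methoxy-4-oxobutan-2-yl] 1-[2-(trimethylsilyl)ethyl] (2R,3E,6R)-2-[(1R,2S)-1-[(tert-butyldimethylsilyl)oxy]-2-methylbutyl]-6-methyl-9-oxoundec-3-enedioate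
Product: 25 (2R,3E,6R)-2-[(1R,2S)-1-[(tert-butyldimethylsilyl)oxy]-2-methylbutyl]-9-[(6R)-4-hydroxy-6-methyl-2-oxo-5,6-dihydro-2H-pyran-3-yl]-6-methyl-9-oxonon-3-enoic acid, via C5 carboxylate 24 (not isolated)
Conditions: Bu4NF (excess), THF, 0 °C → rt; then 1 M HCl
Reagents that add atoms: none
Why: This is a Lacey–Dieckmann (intramolecular Claisen) condensation in which fluoride first removes the 2-(trimethylsilyl)ethyl group by β-elimination (Me3SiF and ethene) to leave the C5 carboxylate 24 and then, acting as a base, deprotonates the doubly activated C3' methylene of the acylacetate. The C3' enolate adds to the methyl ester carbonyl C4' and methoxide is expelled, which forms the C3'–C4' bond, and deprotonation of the resulting tricarbonyl makes the closure irreversible. The ring O1'–C2'–C3'–C4'–C5'–C6' closes in the 6-exo-trig mode, and the closest known reaction type is the base- or fluoride-mediated Dieckmann cyclisation of acylacetates of hydroxy and amino esters to 3-acyltetronic acids, 3-acyltetramic acids and 3-acyl-dihydropyran-2,4-diones. No stereocentre is created: C6' is the untouched carbinol carbon of 22, and C5 is protected from epimerisation and from conjugation of the alkene because it sits next to a carboxylate. The step needs C-acylation to win over E1cB loss of the acylacetate across C5'–C6'; this is secured by the much higher acidity of the C3' hydrogens compared with the ester α-hydrogens, and the product, held as its enolate, is inert to further base.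

Step 19
Reactants: 25 (2R,3E,6R)-2-[(1R,2S)-1-[(tert-butyldimethylsilyl)oxy]-2-methylbutyl]-9-[(6R)-4-hydroxy-6-methyl-2-oxo-5,6-dihydro-2H-pyran-3-yl]-6-methyl-9-oxonon-3-enoic acid
Product: 26 (2R,3E,6R)-2-[(1R,2S)-1-hydroxy-2-methylbutyl]-9-[(6R)-4-hydroxy-6-methyl-2-oxo-5,6-dihydro-2H-pyran-3-yl]-6-methyl-9-oxonon-3-enoic acid
Conditions: 48% aq. HF, MeCN, 0 °C → rt
Reagents that add atoms: none
Why: Silyl ether cleavage with acidic fluoride removes the hindered secondary silyl group, and the β-hydroxy acid, the E-alkene and the acyl-dihydropyranone are stable to aqueous HF.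

Compound list
1 | (S)-2-methylbutan-1-ol | CC[C@H](C)CO | starting material
2 | (S)-2-methylbutanal | CC[C@H](C)C=O | intermediate
3 | ethyl (2E,4S)-4-methylhex-2-enoate | CC[C@H](C)/C=C/C(=O)OCC | intermediate
4 | (2E,4S)-4-methylhex-2-en-1-ol | CC[C@H](C)/C=C/CO | intermediate
5 | [(2R,3R)-3-[(2S)-butan-2-yl]oxiran-2-yl]methanol | CC[C@H](C)[C@H]1O[C@@H]1CO | intermediate
6 | (2S,3R,4S)-2-ethenyl-4-methylhexane-1,3-diol | CC[C@H](C)[C@@H](O)[C@@H](C=C)CO | intermediate
7 | (2S,3R,4S)-1,3-bis[(tert-butyldimethylsilyl)oxy]-2-ethenyl-4-methylhexane | CC[C@H](C)[C@@H](O[Si](C)(C)C(C)(C)C)[C@@H](C=C)CO[Si](C)(C)C(C)(C)C | intermediate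
8 | (2S,3R,4S)-3-[(tert-butyldimethylsilyl)oxy]-2-{[(tert-butyldimethylsilyl)oxy]methyl}-4-methylhexanal (C1–C6 aldehyde) | CC[C@H](C)[C@@H](O[Si](C)(C)C(C)(C)C)[C@@H](C=O)CO[Si](C)(C)C(C)(C)C | intermediate
9 | (R)-citronellol, (3R)-3,7-dimethyloct-6-en-1-ol | OCC[C@H](C)CCC=C(C)C | starting material
10 | 5-{[(3R)-3,7-dimethyloct-6-en-1-yl]sulfanyl}-1-phenyl-1H-tetrazole | c1ccccc1-n1nnnc1SCC[C@H](C)CCC=C(C)C | intermediate
11 | 5-{[(3R)-3,7-dimethyloct-6-en-1-yl]sulfonyl}-1-phenyl-1H-tetrazole (C7–C12 sulfone) | c1ccccc1-n1nnnc1S(=O)(=O)CC[C@H](C)CCC=C(C)C | intermediate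
12 | (3S,4R,5S,6E,9R)-4-[(tert-butyldimethylsilyl)oxy]-5-{[(tert-butyldimethylsilyl)oxy]methyl}-3,9,13-trimethyltetradeca-6,12-diene | CC[C@H](C)[C@@H](O[Si](C)(C)C(C)(C)C)[C@@H](/C=C/C[C@H](C)CCC=C(C)C)CO[Si](C)(C)C(C)(C)C | intermediate
13 | (2S,3E,6R)-2-[(1R,2S)-1-[(tert-butyldimethylsilyl)oxy]-2-methylbutyl]-6,10-dimethylundeca-3,9-dien-1-ol | CC[C@H](C)[C@@H](O[Si](C)(C)C(C)(C)C)[C@@H](/C=C/C[C@H](C)CCC=C(C)C)CO | intermediate
14 | (2R,3E,6R)-2-[(1R,2S)-1-[(tert-butyldimethylsilyl)oxy]-2-methylbutyl]-6,10-dimethylundeca-3,9-dienal | CC[C@H](C)[C@@H](O[Si](C)(C)C(C)(C)C)[C@@H](/C=C/C[C@H](C)CCC=C(C)C)C=O | intermediate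
15 | (2R,3E,6R)-2-[(1R,2S)-1-[(tert-butyldimethylsilyl)oxy]-2-methylbutyl]-6,10-dimethylundeca-3,9-dienoic acid | CC[C@H](C)[C@@H](O[Si](C)(C)C(C)(C)C)[C@@H](/C=C/C[C@H](C)CCC=C(C)C)C(=O)O | intermediate
16 | 2-(trimethylsilyl)ethyl (2R,3E,6R)-2-[(1R,2S)-1-[(tert-butyldimethylsilyl)oxy]-2-methylbutyl]-6,10-dimethylundeca-3,9-dienoate | CC[C@H](C)[C@@H](O[Si](C)(C)C(C)(C)C)[C@@H](/C=C/C[C@H](C)CCC=C(C)C)C(=O)OCC[Si](C)(C)C | intermediate
17 | 2-(trimethylsilyl)ethyl (2R,3E,6R)-2-[(1R,2S)-1-[(tert-butyldimethylsilyl)oxy]-2-methylbutyl]-8-(3,3-dimethyloxiran-2-yl)-6-methyloct-3-enoate (both oxirane epimers) | CC[C@H](C)[C@@H](O[Si](C)(C)C(C)(C)C)[C@@H](/C=C/C[C@H](C)CCC1OC1(C)C)C(=O)OCC[Si](C)(C)C | intermediate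
18 | 2-(trimethylsilyl)ethyl (2R,3E,6R)-2-[(1R,2S)-1-[(tert-butyldimethylsilyl)oxy]-2-methylbutyl]-6-methyl-9-oxonon-3-enoate | CC[C@H](C)[C@@H](O[Si](C)(C)C(C)(C)C)[C@@H](/C=C/C[C@H](C)CCC=O)C(=O)OCC[Si](C)(C)C | intermediate
19 | (4R,6E,8R)-8-[(1R,2S)-1-[(tert-butyldimethylsilyl)oxy]-2-methylbutyl]-4-methyl-9-oxo-9-[2-(trimethylsilyl)ethoxy]non-6-enoic acid | CC[C@H](C)[C@@H](O[Si](C)(C)C(C)(C)C)[C@@H](/C=C/C[C@H](C)CCC(=O)O)C(=O)OCC[Si](C)(C)C | intermediate
20 | Meldrum's acid, 2,2-dimethyl-1,3-dioxane-4,6-dione | CC1(C)OC(=O)CC(=O)O1 | starting material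
21 | acyl Meldrum's acid of 19: 5-(1-hydroxyalkylidene)-2,2-dimethyl-1,3-dioxane-4,6-dione carrying the C1–C11 chain | CC[C@H](C)[C@@H](O[Si](C)(C)C(C)(C)C)[C@@H](/C=C/C[C@H](C)CCC(O)=C1C(=O)OC(C)(C)OC1=O)C(=O)OCC[Si](C)(C)C | intermediate
22 | methyl (R)-3-hydroxybutanoate | C[C@@H](O)CC(=O)OC | starting material
23 | 11-[(2R)-4-methoxy-4-oxobutan-2-yl] 1-[2-(trimethylsilyl)ethyl] (2R,3E,6R)-2-[(1R,2S)-1-[(tert-butyldimethylsilyl)oxy]-2-methylbutyl]-6-methyl-9-oxoundec-3-enedioate (precursor of the key step) | CC[C@H](C)[C@@H](O[Si](C)(C)C(C)(C)C)[C@@H](/C=C/C[C@H](C)CCC(=O)CC(=O)O[C@H](C)CC(=O)OC)C(=O)OCC[Si](C)(C)C | intermediate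
24 | C5 carboxylic acid of 23 (present as its tetrabutylammonium carboxylate) | CC[C@H](C)[C@@H](O[Si](C)(C)C(C)(C)C)[C@@H](/C=C/C[C@H](C)CCC(=O)CC(=O)O[C@H](C)CC(=O)OC)C(=O)O | intermediate
25 | (2R,3E,6R)-2-[(1R,2S)-1-[(tert-butyldimethylsilyl)oxy]-2-methylbutyl]-9-[(6R)-4-hydroxy-6-methyl-2-oxo-5,6-dihydro-2H-pyran-3-yl]-6-methyl-9-oxonon-3-enoic acid (product of the key step) | CC[C@H](C)[C@@H](O[Si](C)(C)C(C)(C)C)[C@@H](/C=C/C[C@H](C)CCC(=O)C1=C(O)C[C@@H](C)OC1=O)C(=O)O | intermediate
26 | (2R,3E,6R)-2-[(1R,2S)-1-hydroxy-2-methylbutyl]-9-[(6R)-4-hydroxy-6-methyl-2-oxo-5,6-dihydro-2H-pyran-3-yl]-6-methyl-9-oxonon-3-enoic acid | CC[C@H](C)[C@@H](O)[C@@H](/C=C/C[C@H](C)CCC(=O)C1=C(O)C[C@@H](C)OC1=O)C(=O)O | target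

Total step count: 19. Longest linear sequence: 17 steps (steps 1–6 and 9–19, from 1); the sulfone branch (steps 7 and 8) adds two.

Steps most likely to fail

Step 4. The vinyl nucleophile may attack the epoxide at C4 as well as at C5, or the alkoxide may undergo Payne migration before the opening, so that regiochemical purity and the supply of the C5 stereocentre suffer. The fallback sets out from aldehyde 2 (used as its dichloromethane solution) and comes back to the route at aldehyde 8; it forms the C4–C5 bond by an aldol addition instead of opening an epoxide.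
- Aldehyde 2 would be added to the dibutylboron dienolate of commercial (4S)-4-benzyl-3-[(2E)-but-2-enoyl]-1,3-oxazolidin-2-one (Bu2BOTf, Et3N, CH2Cl2, −78 °C). This Evans syn aldol addition at the α-carbon would give (4S)-4-benzyl-3-[(2S,3R,4S)-2-ethenyl-3-hydroxy-4-methylhexanoyl]-1,3-oxazolidin-2-one F1, in which the imide carbon is the future C6 and the vinyl group the future hydroxymethyl arm on C5.
- Silylation (TBSOTf, 2,6-lutidine) would give the silyl ether F2, and LiBH4 would remove the auxiliary to give (2R,3R,4S)-3-[(tert-butyldimethylsilyl)oxy]-2-ethenyl-4-methylhexan-1-ol F3.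
- The hydroxyl of F3 would be masked as the 4-methoxybenzyl ether F4 (4-methoxybenzyl trichloroacetimidate, cat. camphorsulfonic acid).
- Ozonolysis with NaBH4 work-up would turn the vinyl group into the hydroxymethyl group of (2R,3R,4S)-3-[(tert-butyldimethylsilyl)oxy]-2-{[(4-methoxybenzyl)oxy]methyl}-4-methylhexan-1-ol F5.
- Silylation (TBSCl, imidazole) would give the bis-silyl ether F6, and DDQ would free the C6 alcohol (2S,3R,4S)-3-[(tert-butyldimethylsilyl)oxy]-2-{[(tert-butyldimethylsilyl)oxy]methyl}-4-methylhexan-1-ol F7.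
- Dess–Martin oxidation of F7 would give 8.

Step 9. The metalated sulfone may act as a base toward the hindered α-branched aldehyde, which would epimerise C5 or expel silanolate, and the E-selectivity may erode. The fallback sets out from 8 and comes back at 12 with the roles of the two partners exchanged.
- Reduction of 8 with NaBH4 would give the alcohol F7 already described in the fallback for step 4.
- Mitsunobu reaction with 1-phenyl-1H-tetrazole-5-thiol would give 5-({(2S,3R,4S)-3-[(tert-butyldimethylsilyl)oxy]-2-{[(tert-butyldimethylsilyl)oxy]methyl}-4-methylhexyl}sulfanyl)-1-phenyl-1H-tetrazole F8.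
- Oxidation with (NH4)6Mo7O24·4H2O and H2O2 would give the corresponding sulfone F9, whose carbanion has no leaving group on the neighbouring carbon.
- Deprotonation with KN(SiMe3)2 in DME and addition of commercial (R)-citronellal (O=CC[C@H](C)CCC=C(C)C) would give 12, with C5 never placed next to a carbonyl group.

Step 18. E1cB expulsion of the acylacetate from the β-acyloxy ester, or epimerisation at C5 before the silylethyl ester has been cleaved, may outrun the ring closure. The fallback sets out from acid 19 and ester 22 and comes back at 25; it forms the C12–C3' bond on a ring that is closed beforehand.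
- Claisen condensation of 22 with an excess of the lithium enolate of tert-butyl acetate (THF, −78 °C) would give tert-butyl (5R)-5-hydroxy-3-oxohexanoate F10.
- Trifluoroacetic acid would lactonise F10 to (6R)-6-methyloxane-2,4-dione F11.
- Acid 19 would be coupled to F11 with DCC and DMAP; under these conditions the first-formed enol ester rearranges to the 3-acyl compound, the 2-(trimethylsilyl)ethyl ester of 25 F12.
- Bu4NF would then cleave the silylethyl ester of F12 to give 25.

Further compounds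
F1 | step 4 | (4S)-4-benzyl-3-[(2S,3R,4S)-2-ethenyl-3-hydroxy-4-methylhexanoyl]-1,3-oxazolidin-2-one | CC[C@H](C)[C@@H](O)[C@@H](C(=O)N1[C@@H](Cc2ccccc2)COC1=O)C=C
F2 | step 4 | (4S)-4-benzyl-3-[(2S,3R,4S)-3-[(tert-butyldimethylsilyl)oxy]-2-ethenyl-4-methylhexanoyl]-1,3-oxazolidin-2-one | CC[C@H](C)[C@@H](O[Si](C)(C)C(C)(C)C)[C@@H](C(=O)N1[C@@H](Cc2ccccc2)COC1=O)C=C
F3 | step 4 | (2R,3R,4S)-3-[(tert-butyldimethylsilyl)oxy]-2-ethenyl-4-methylhexan-1-ol | CC[C@H](C)[C@@H](O[Si](C)(C)C(C)(C)C)[C@@H](CO)C=C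
F4 | step 4 | 4-methoxybenzyl ether of F3 | CC[C@H](C)[C@@H](O[Si](C)(C)C(C)(C)C)[C@@H](COCc1ccc(OC)cc1)C=C
F5 | step 4 | (2R,3R,4S)-3-[(tert-butyldimethylsilyl)oxy]-2-{[(4-methoxybenzyl)oxy]methyl}-4-methylhexan-1-ol | CC[C@H](C)[C@@H](O[Si](C)(C)C(C)(C)C)[C@@H](COCc1ccc(OC)cc1)CO
F6 | step 4 | tert-butyldimethylsilyl ether of F5 | CC[C@H](C)[C@@H](O[Si](C)(C)C(C)(C)C)[C@@H](COCc1ccc(OC)cc1)CO[Si](C)(C)C(C)(C)C
F7 | step 4 | (2S,3R,4S)-3-[(tert-butyldimethylsilyl)oxy]-2-{[(tert-butyldimethylsilyl)oxy]methyl}-4-methylhexan-1-ol | CC[C@H](C)[C@@H](O[Si](C)(C)C(C)(C)C)[C@@H](CO)CO[Si](C)(C)C(C)(C)C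
F8 | step 9 | 5-({(2S,3R,4S)-3-[(tert-butyldimethylsilyl)oxy]-2-{[(tert-butyldimethylsilyl)oxy]methyl}-4-methylhexyl}sulfanyl)-1-phenyl-1H-tetrazole | CC[C@H](C)[C@@H](O[Si](C)(C)C(C)(C)C)[C@@H](CSc1nnnn1-c1ccccc1)CO[Si](C)(C)C(C)(C)C
F9 | step 9 | 5-({(2S,3R,4S)-3-[(tert-butyldimethylsilyl)oxy]-2-{[(tert-butyldimethylsilyl)oxy]methyl}-4-methylhexyl}sulfonyl)-1-phenyl-1H-tetrazole | CC[C@H](C)[C@@H](O[Si](C)(C)C(C)(C)C)[C@@H](CS(=O)(=O)c1nnnn1-c1ccccc1)CO[Si](C)(C)C(C)(C)C
F10 | step 18 | tert-butyl (5R)-5-hydroxy-3-oxohexanoate | C[C@@H](O)CC(=O)CC(=O)OC(C)(C)C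
F11 | step 18 | (6R)-6-methyloxane-2,4-dione | C[C@@H]1CC(=O)CC(=O)O1
F12 | step 18 | 2-(trimethylsilyl)ethyl (2R,3E,6R)-2-[(1R,2S)-1-[(tert-butyldimethylsilyl)oxy]-2-methylbutyl]-9-[(6R)-4-hydroxy-6-methyl-2-oxo-5,6-dihydro-2H-pyran-3-yl]-6-methyl-9-oxonon-3-enoate | CC[C@H](C)[C@@H](O[Si](C)(C)C(C)(C)C)[C@@H](/C=C/C[C@H](C)CCC(=O)C1=C(O)C[C@@H](C)OC1=O)C(=O)OCC[Si](C)(C)C
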